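The flask holds 1.5 M each of left-handed and right-handed substrate, with the solid reagent undissolved at the start and the free catalyst single-handed.

the same everywhere: free catalyst 15 mol%

|  | left-handed substrate | right-handed substrate | solid reagent | remark | time |
|---|---|---|---|---|---|
| spring | 0.75 M | 0.75 M | 1.1 equiv | run made earlier |  |
| winter | 1.1 M | 1.1 M | 1.1 equiv | run made earlier |  |
| flask | 1.5 M | 1.5 M | 1.10 equiv |  | 15 h |

- spring (time / h: right-handed substrate / %, left-handed substrate / %, left-handed product / %): 0.833: 50, 49, 2; 2.50: 48, 45, 3; 4.00: 50, 39, 9; 6.00: 47, 36, 15; 10.0: 47, 29, 21; 12.0: 44, 25, 24; 15.0: 44, 25, 25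
- winter (time / h: right-handed substrate / %, left-handed substrate / %, left-handed product / %): 1.33: 51, 49, 3; 2.00: 47, 44, 8; 3.00: 48, 41, 11; 4.00: 45, 37, 14; 6.00: 44, 30, 18; 10.0: 43, 21, 27; 15.0: 42, 17, 30

(readings scatter by 1.5 percentage points)

- free catalyst is single-handed; left-handed substrate and right-handed substrate are mirror images of each other, charged as a racemate, each of them at the stated concentration
- solid, in amounts per volume of the solution: solid reagent
- the earlier runs were read with a standard deviation of 1.5 percentage points
- at the start none of the solid reagent is in solution

- whether the excess of right-handed substrate over left-handed substrate among what is left of the two reaches 99% by 15 h (no / yes)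
- the highest excess of right-handed substrate over left-handed substrate among what is left of the two up to 15 h

For the next person at the bench, this note's own reckoning counts turnovers. Taking one solid reagent per substrate turned over, the flask's charge pays for 7.33 turnovers per catalyst charged, and this turnover budget, equivalents of solid reagent over catalyst loading, is the same in the winter run, which by the readings of its substrates had spent about 5.47 by 15.0 h. Even with its budget fully spent, the flask keeps 0.900 of one substrate charge as the two substrates together, so an excess of 99% demands a selectivity factor, the ratio of the logarithms of the fractions left, of 49.0. The winter readings give about 6.19, far less, so this reckoning says no. Nothing should be added to the flask, so that the count of 7.33 stays the one reckoned here.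

The forecast says no, with a top of 53%, holding that “The excess rises steadily”.

The flask gives no and 48.8%.

    partner + free catalyst + left-handed substrate → free catalyst + left-handed product (k = 3.13 × 10⁻⁴ M⁻² s⁻¹)
    partner + free catalyst + right-handed substrate → free catalyst + right-handed product (k = 5.75 × 10⁻⁵ M⁻² s⁻¹)
    solid reagent ⇌ partner, rate k3*(cs3 - [partner]) while solid is left; crystals form when [partner] > cs3 (solubility = 0.960 M, k = 2.08 × 10⁻⁴ s⁻¹)
    free catalyst ⇌ dormant form (K = 0.450, k = 0.00104 s⁻¹)
    free catalyst → spent catalyst (k = 1.37 × 10⁻⁷ s⁻¹)

At 15.0 h the flask holds 36.5% left-handed and 10.7% right-handed product, which is 6.29 turnovers, fewer than the budget of 7.33, with 0.235 M of partner, the dissolved reagent, still in solution. The neighbouring flask read at 2.5 d holds 41.2% and 13.7%, which is 7.31 turnovers, level with the budget. There the solid reagent, the limiting reagent, is first to run out, with 0% solid and 0.00490 M of partner left, and the highest excess is 61.0%.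

The runs stem from a simulated flask for an exercise; scatter was added.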